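All runs are calculated from invented constants.

The cedar run carried more L than birch and its J readings topped out higher, at 42.2% against 29.7%, so two chemists dispute the new flask.

| flask | E | L | remark | time | volume of the second phase over the first |
|---|---|---|---|---|---|
| birch | 20 mM | 1.2 equiv | run made earlier |  |  |
| cedar | 20 mM | 1.9 equiv | run made earlier |  |  |
| flask | 20 mM | 2.50 equiv |  | 8.0 d | 0.25 |

| run | time / d | J / % | E / % |
|---|---|---|---|
| birch | 0.417 | 9.6 | 90.6 |
| birch | 0.625 | 13.0 | 84.0 |
| birch | 1.04 | 21.6 | 72.3 |
| birch | 1.67 | 28.4 | 57.4 |
| birch | 3.00 | 29.7 | 37.6 |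
| birch | 5.00 | 27.6 | 19.7 |
| cedar | 0.333 | 8.0 | 87.8 |
| cedar | 0.833 | 24.5 | 66.5 |
| cedar | 1.67 | 38.6 | 40.2 |
| cedar | 2.50 | 42.2 | 24.7 |
| cedar | 4.00 | 37.9 | 10.8 |
| cedar | 5.00 | 35.6 | 8.6 |

(each reading ± 1 percentage point)

- in the second phase: L; everything else is in the first
- charges count per volume of the first phase; a concentration in a rate is the amount of a species over the volume of its own phase; every rate counts per litre of the first phase
- the earlier runs hold the two phases in the same ratio of volumes as the flask asked about

1. amount of J at 8.0 d, in percent of the E charged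
2. the change that raises the amount of J at 8.0 d, in percent of the E charged most ("none" if none brings more than 2 percentage points) (Wednesday's / Sunday's / none)
3. amount of J at 8.0 d, in percent of the E charged, after Wednesday's

Paul reads that comparison forward: more L, more J, so the flask should end above cedar's top reading. Ruth asks which side of a crossing the reading at 8.0 d lies on.

E falls with a first-order constant k, read as 0.331 d⁻¹ in birch and 0.571 d⁻¹ in cedar. Scaling cedar by equivalents gives 0.752 d⁻¹ for the flask. At cedar's top, feed equals loss, so J's loss constant λ = kE/J reads 0.334 d⁻¹. For a chain E → J → onward, the top lies at ln(k/λ)/(k − λ), which gives 1.94 d for the flask. This is the crossing time t×, when the feed of J from E falls to the loss of J. Birch's own k gives 3.01 d, beside its top reading at 3.00 d. With the L doubled, t× moves to 1.29 d. Both crossings come far earlier than 8.0 d, so Ruth expects extra L to matter little there.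

That reckoning gives a time, not a yield. The forecast supplies the yield: 30%, best change none, and 30% after Wednesday's, on the ground that “J sits near its late plateau”.

The flask gives 27.7%. Sunday's adds 1.3 percentage points; Wednesday's shifts it by −0.13 points, to 27.6%, so the answer is none.

    Z ⇌ L, rate k1*([Z] - [L]/K1) per volume of the first phase (partition coefficient = 0.437, kL = 0.0202 h⁻¹)
    E + Z → J (k = 0.828 M⁻¹ h⁻¹)
    J ⇌ D (K = 2.80, k = 0.0101 h⁻¹)
    E + J → G (k = 0.524 M⁻¹ h⁻¹)

Ruth's side holds at 8.0 d, but Paul's has its region near t×: a neighbouring flask with the same amounts, left until 50 h, holds 48.1% J, more than cedar's top reading. A second neighbouring flask, left until 5.0 d, holds 37.3% J, and the flask itself holds 27.7% at 8.0 d, when J is made at 0.0912 of the rate it is used up, each step taken net. The flask is not at rest: E, the limiting reagent, stands at 0.37%, and by 80.0 d D climbs from 50.6% to 57.9%, while G stays at 21.4% and J sinks to 20.7%.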